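Slowness was my way in: in birch, the coldest flask, Q takes on average 5.70 h to become X, whereas G refills the solution with E in about 4.28 min, so X arrives late.

| flask | Z | G | Q | temperature | time |
|---|---|---|---|---|---|
| maple | 1.0 M | 200 mM (held) | 120 mM | 90 °C | 20 h |
| ash | 1.0 M | 200 mM (held) | 120 mM | 110 °C | 20 h |
| elm | 1.0 M | 200 mM (held) | 120 mM | 130 °C | 20 h |
| birch | 1.0 M | 200 mM (held) | 120 mM | 70 °C | 20 h |

    Z + E ⇌ Z.E (K1 = 13 M⁻¹, k1 = 0.00170 M⁻¹ s⁻¹, Ea1 = 64.0 kJ mol⁻¹, ΔH1 = 0 kJ mol⁻¹)
    Z + E ⇌ L (K2 = 75 M⁻¹, k2 = 8.68 × 10⁻⁴ M⁻¹ s⁻¹, Ea2 = 74.0 kJ mol⁻¹, ΔH2 = −82.0 kJ mol⁻¹)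
    Z.E + X ⇌ L + X, rate k3*[X]*[Z.E] forward; the back reaction follows from the equilibrium constant (k3 = 8.31 × 10⁻⁴ M⁻¹ s⁻¹, Ea3 = 64.0 kJ mol⁻¹)
    G ⇌ E, rate k4*(csat - [E]) (k4 = 0.00389 s⁻¹, csat = 200 mM)
    E + Q → X + D (k5 = 9.78 × 10⁻⁴ M⁻¹ s⁻¹, Ea5 = 72.0 kJ mol⁻¹)
    (constants at 90 °C)

- at the start none of E is dissolved
- all constants are for 90 °C and move with temperature by the activation energies and enthalpies

- the flask with the highest amount of Z.E, in percent of the Z charged ("all alike" if they lie within 1.5 percentage points) (maple / ash / elm / birch / all alike)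
- final Z.E, as a percentage of the Z charged, in maple
- final Z.E, as a percentage of the Z charged, in ash
- final Z.E, as a percentage of the Z charged, in elm
- final Z.E, as a percentage of the Z charged, in birch

I looked for the concentration that sets the order of the rates. In birch Z takes up E with pseudo-first-order constants 0.356 h⁻¹ towards Z.E and 0.150 h⁻¹ towards L, and Z.E returns to Z at 0.137 h⁻¹. These hold with cE at csat, and they may, because G can supply 2.80 M h⁻¹, more than the 0.506 M h⁻¹ that the full charge of Z takes up at the start.

Then I bracketed birch. From above, I dropped X: the remaining linear pair decays at the slow rate 0.0337 h⁻¹ and leaves Z.E at 31.5 %. From below, Z.E falling towards equilibrium at csat has the floor 3.39 %.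

To tighten this I used the exposure, 1.51: k3 times cX summed over the run, with cX growing as Q converts, which counts how many e-foldings of drain X has delivered. Z.E holds a share 72.2 % of Z plus Z.E, so I shrank the gap between bound and floor by exp(−share × exposure), which gave 12.9 %.

Maple's exposure is 6.67, which leaves hardly any of the gap, and k3 is larger still in ash and elm. So I took equilibrium shares for these: 14.0 % in maple, 35.9 % in ash and 56.4 % in elm. The highest was elm.

The forecast named elm and gave 14 %, 35.9 %, 56.4 % and, inside my bracket, 11.5 % for birch, from “piecewise eigenvalue estimates”.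

The simulation gave elm, with 14.0 % in maple, 35.9 % in ash, 56.4 % in elm and 11.9 % in birch, a little under my birch figure.

Birch's reading puts Z.E at 30.3 % of the gap, where exposure had promised 33.6 %. The neighbouring flask is birch charged with 0.048 M of Q. Its bound and floor stay as they were, since neither contains X, but its exposure shrinks with the charge to 0.604. The same reckoning then gave 21.6 %. That neighbouring flask ended with 21.0 % of the Z charged as Z.E.

The constants used here are invented; no experiment stands behind them.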